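The route rests on disconnecting the 1,2-dioxolane (O1, O2, C3, C4, C5) at the O2–C3 bond and at the exocyclic C3–CH2CO2H bond: C3, the ring carbon between O2 and C4, is treated as a masked ketone. The precursor is therefore an open-chain β-(silylperoxy) methyl ketone in which only the C5 peroxide stereocentre (from stereoinvertive perhydrolysis of an oxetane) and the side-chain centre (from (R)-citronellal) exist. In one operation a silyl triflate closes the peroxide oxygen onto the ketone (5-exo), the cyclic peroxyketal ionises to a peroxycarbenium ion, and a silyl ketene acetal adds. This creates the ring, the quaternary C3 and the acetate arm.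

Key step: step 13

Remark on the chemistry: (R)-citronellal and (E)-1-phenylbuta-1,3-diene are taken as purchased. Minor diastereomers expected in steps 4 and 13 are assumed to be removed by chromatography at those stages.

Step 1
Reactants: 1 (R)-citronellal
Product: 2 (4R)-4,8-dimethylnon-7-en-1-yne
Conditions: dimethyl (1-diazo-2-oxopropyl)phosphonate, K2CO3, MeOH, 0 °C → rt
Reagents that add atoms: dimethyl (1-diazo-2-oxopropyl)phosphonate, CC(=O)C(=[N+]=[N-])P(=O)(OC)OC
Why: Seyferth–Gilbert homologation (Ohira–Bestmann variant) turns the aldehyde into the terminal alkyne under mild base without touching the β-stereocentre or the trisubstituted alkene.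

Step 2
Reactants: 2 (4R)-4,8-dimethylnon-7-en-1-yne
Product: 4 (3E,6R)-4,6,10-trimethylundeca-3,9-dien-2-one, via alkenylalane 3 (not isolated)
Conditions: Me3Al, Cp2ZrCl2 (cat.), CH2Cl2, 0 °C → rt; then AcCl, Pd(PPh3)4 (cat.), THF, 0 °C
Reagents that add atoms: trimethylaluminium, C[Al](C)C; acetyl chloride, CC(=O)Cl
Why: Zirconium-catalysed syn-carboalumination (Negishi) puts methyl on the internal and aluminium on the terminal alkyne carbon, and Pd-catalysed acylation of the alkenylalane with retention should give the (E)-enone, the remote trisubstituted alkene being inert.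

Step 3
Reactants: 4 (3E,6R)-4,6,10-trimethylundeca-3,9-dien-2-one
Product: 5 (2R,3E,6R)-4,6,10-trimethylundeca-3,9-dien-2-ol
Conditions: (S)-2-methyl-CBS-oxazaborolidine (cat.), catecholborane, toluene, −78 °C
Reagents that add atoms: none
Why: Corey–Bakshi–Shibata reduction, in which the alkenyl group acts as the large substituent so that the (S)-catalyst should deliver hydride in a 1,2-sense to give the (R)-carbinol, while catecholborane at −78 °C leaves the alkenes alone.

Step 4
Reactants: 5 (2R,3E,6R)-4,6,10-trimethylundeca-3,9-dien-2-ol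
Product: 6 (1R)-1-[(2S,3S)-3-[(2R)-2,6-dimethylhept-5-en-1-yl]-3-methyloxiran-2-yl]ethan-1-ol
Conditions: Ti(OiPr)4 (cat.), t-BuOOH (anhydrous, decane), 4 Å MS, CH2Cl2, −20 °C
Reagents that add atoms: tert-butyl hydroperoxide, CC(C)(C)OO
Why: Hydroxyl-directed titanium alkoxide epoxidation, in which A(1,3) strain with the methyl cis to the carbinol holds the carbinol hydrogen in the alkene plane so that oxygen is delivered to the face syn to OH, setting both oxirane centres (threo) from the carbinol centre while the undirected remote alkene should not react.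

Step 5
Reactants: 6 (1R)-1-[(2S,3S)-3-[(2R)-2,6-dimethylhept-5-en-1-yl]-3-methyloxiran-2-yl]ethan-1-ol
Product: 7 (2R,4S,6R)-4,6,10-trimethylundec-9-ene-2,4-diol
Conditions: Red-Al, THF, 0 °C → rt
Reagents that add atoms: none
Why: Alkoxide-directed hydride opening of the 2,3-epoxy alcohol at the only non-quaternary oxirane carbon (SN2) leaves the tertiary C–O bond and its configuration intact and gives the 1,3-diol.

Step 6
Reactants: 7 (2R,4S,6R)-4,6,10-trimethylundec-9-ene-2,4-diol
Product: 9 (2S,4S)-2-[(2R)-2,6-dimethylhept-5-en-1-yl]-2,4-dimethyloxetane, via secondary tosylate 8 (not isolated)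
Conditions: n-BuLi (1 equiv), THF, −78 → 0 °C; TsCl; then KOt-Bu, 0 → 40 °C
Reagents that add atoms: none
Why: Intramolecular Williamson etherification (4-exo-tet), in which the unhindered secondary hydroxyl is sulfonylated selectively and the tertiary alkoxide displaces it with inversion, the quaternary carbinol centre being retained.

Step 7
Reactants: 9 (2S,4S)-2-[(2R)-2,6-dimethylhept-5-en-1-yl]-2,4-dimethyloxetane
Product: 10 (4R)-5-[(2S,4S)-2,4-dimethyloxetan-2-yl]-4-methylpentanal
Conditions: O3, CH2Cl2/MeOH, −78 °C; then PPh3, −78 °C → rt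
Reagents that add atoms: ozone, [O-][O+]=O
Why: Ozonolysis with reductive work-up cleaves the only alkene to the aldehyde and leaves the oxetane untouched.

Step 8
Reactants: 10 (4R)-5-[(2S,4S)-2,4-dimethyloxetan-2-yl]-4-methylpentanal
Product: 11 (2S,4S)-2-[(2R,5E)-6-iodo-2-methylhex-5-en-1-yl]-2,4-dimethyloxetane
Conditions: CrCl2, CHI3, THF/1,4-dioxane, 0 °C → rt
Reagents that add atoms: iodoform, IC(I)I
Why: Takai olefination, in which the gem-dichromium species from iodoform adds to the aldehyde and eliminates to the (E)-iodoalkene under neutral, aldehyde-selective conditions.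

Step 9
Reactants: 11 (2S,4S)-2-[(2R,5E)-6-iodo-2-methylhex-5-en-1-yl]-2,4-dimethyloxetane; 12 (E)-1-phenylbuta-1,3-diene
Product: 14 (2S,4S)-2,4-dimethyl-2-[(2R,5E,9E)-2-methyl-10-phenyldeca-5,9-dien-1-yl]oxetane, via alkylborane 13 (not isolated)
Conditions: 12, 9-BBN-H (1 equiv), THF, 0 °C → rt; then 11, PdCl2(dppf) (cat.), 3 M aq NaOH, THF, 50 °C
Reagents that add atoms: none
Why: B-alkyl Suzuki–Miyaura coupling, in which 9-BBN hydroborates only the terminal vinyl group of the diene at its terminal carbon and the alkylborane couples with the iodoalkene with retention of both (E)-alkenes.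

Step 10
Reactants: 14 (2S,4S)-2,4-dimethyl-2-[(2R,5E,9E)-2-methyl-10-phenyldeca-5,9-dien-1-yl]oxetane
Product: 15 (2S,4R,6R,9E,13E)-4-hydroperoxy-4,6-dimethyl-14-phenyltetradeca-9,13-dien-2-ol
Conditions: anhydrous H2O2 in Et2O (excess), TMSOTf (cat.), −78 → −20 °C
Reagents that add atoms: hydrogen peroxide, OO
Why: Lewis-acid-promoted perhydrolysis of the oxetane, in which hydrogen peroxide opens the activated ring at the tertiary carbon in an SN2-like, stereoinvertive substitution that sets the (4R) tertiary hydroperoxide and releases the secondary alcohol.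

Step 11
Reactants: 15 (2S,4R,6R,9E,13E)-4-hydroperoxy-4,6-dimethyl-14-phenyltetradeca-9,13-dien-2-ol
Product: 16 (2S,4R,6R,9E,13E)-4,6-dimethyl-14-phenyl-4-[(triethylsilyl)peroxy]tetradeca-9,13-dien-2-ol
Conditions: Et3SiCl (1.05 equiv), Et3N, CH2Cl2, −40 °C
Reagents that add atoms: chlorotriethylsilane, CC[Si](Cl)(CC)CC
Why: Chemoselective O-silylation, in which the hydroperoxide (more acidic and an α-effect nucleophile) should be silylated ahead of the secondary alcohol.

Step 12
Reactants: 16 (2S,4R,6R,9E,13E)-4,6-dimethyl-14-phenyl-4-[(triethylsilyl)peroxy]tetradeca-9,13-dien-2-ol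
Product: 17 (4R,6R,9E,13E)-4,6-dimethyl-14-phenyl-4-[(triethylsilyl)peroxy]tetradeca-9,13-dien-2-one
Conditions: Dess–Martin periodinane, CH2Cl2, 0 °C → rt
Reagents that add atoms: none
Why: Dess–Martin oxidation of the secondary alcohol under non-basic conditions should give the β-(silylperoxy) ketone without β-elimination, and erases the carbinol centre that has served its purpose.

Step 13
Reactants: 17 (4R,6R,9E,13E)-4,6-dimethyl-14-phenyl-4-[(triethylsilyl)peroxy]tetradeca-9,13-dien-2-one
Product: 20 methyl 2-[(3S,5R)-3,5-dimethyl-5-[(2R,5E,9E)-2-methyl-10-phenyldeca-5,9-dien-1-yl]-1,2-dioxolan-3-yl]acetate, via silyloxydioxolane 18 (not isolated), via peroxycarbenium triflate 19 (not isolated)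
Conditions: Et3SiOTf (0.2 equiv), 2,6-di-tert-butyl-4-methylpyridine (0.3 equiv), CH2Cl2, −78 °C; then tert-butyl[(1-methoxyethenyl)oxy]dimethylsilane, −78 → −40 °C; aq NaHCO3
Reagents that add atoms: tert-butyl[(1-methoxyethenyl)oxy]dimethylsilane, C=C(OC)O[Si](C)(C)C(C)(C)C
Why: Proposed new method: the silyl triflate activates the ketone of 17, the silylated peroxide oxygen adds to it with silyl migration to give the cyclic silyl peroxyketal 18, and 18 ionises to the planar peroxycarbenium ion 19, which the silyl ketene acetal captures in a Mukaiyama-type C–C bond formation; the closest known reaction types are the Lewis-acid-mediated substitution of 3-alkoxy-1,2-dioxolanes by silyl ketene acetals through peroxycarbenium ions and the one-flask cyclisation–allylation of silyloxy ketones to 2,2-disubstituted cyclic ethers. The ring closure (O2–C3 bond) is 5-exo-trig and both C3 epimers of 18 converge on the same cation, so the closure itself needs no stereocontrol. The new quaternary centre C3 is set by 1,3-induction from the fixed C5 centre: the nucleophile should enter the cation face anti to the larger, β-branched 2-methylalkyl chain and syn to the C5 methyl, which puts CH2CO2Me trans to the chain as required (3S). The step needs this diastereofacial selectivity, for which the size difference at C5, the bulky silyl ketene acetal and the low temperature are relied on, with the minor C3 epimer removed by chromatography. It also needs chemoselectivity for the ketene acetal over the two chain alkenes as π-nucleophiles, which the much higher nucleophilicity of the ketene acetal and the hindered base (no free triflic acid) should secure. Forming 18 before the ketene acetal is added should suppress an intermolecular aldol addition to the open-chain ketone.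

Step 14
Reactants: 20 methyl 2-[(3S,5R)-3,5-dimethyl-5-[(2R,5E,9E)-2-methyl-10-phenyldeca-5,9-dien-1-yl]-1,2-dioxolan-3-yl]acetate
Product: 21 2-[(3S,5R)-3,5-dimethyl-5-[(2R,5E,9E)-2-methyl-10-phenyldeca-5,9-dien-1-yl]-1,2-dioxolan-3-yl]acetic acid
Conditions: LiOH, THF/H2O, 0 °C; then 1 M HCl to pH 3
Reagents that add atoms: lithium hydroxide, [Li+].[OH-]
Why: Ester saponification at 0 °C should be faster than α-deprotonation, so the β-peroxy ester is hydrolysed without retro-oxa-Michael opening or epimerisation of the dioxolane.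

Compound list
1 | (R)-citronellal, (3R)-3,7-dimethyloct-6-enal | C[C@H](CCC=C(C)C)CC=O | starting material
2 | (4R)-4,8-dimethylnon-7-en-1-yne | C#CC[C@H](C)CCC=C(C)C | intermediate
3 | dimethyl[(1E,4R)-2,4,8-trimethylnona-1,7-dien-1-yl]alumane (alkenylalane) | C[Al](C)/C=C(\C)C[C@H](C)CCC=C(C)C | intermediate (not isolated)
4 | (3E,6R)-4,6,10-trimethylundeca-3,9-dien-2-one | CC(=O)/C=C(\C)C[C@H](C)CCC=C(C)C | intermediate
5 | (2R,3E,6R)-4,6,10-trimethylundeca-3,9-dien-2-ol | C[C@@H](O)/C=C(\C)C[C@H](C)CCC=C(C)C | intermediate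
6 | (1R)-1-[(2S,3S)-3-[(2R)-2,6-dimethylhept-5-en-1-yl]-3-methyloxiran-2-yl]ethan-1-ol | C[C@@H](O)[C@@H]1O[C@@]1(C)C[C@H](C)CCC=C(C)C | intermediate
7 | (2R,4S,6R)-4,6,10-trimethylundec-9-ene-2,4-diol | C[C@@H](O)C[C@](O)(C)C[C@H](C)CCC=C(C)C | intermediate
8 | (2R,4S,6R)-4-hydroxy-4,6,10-trimethylundec-9-en-2-yl 4-methylbenzenesulfonate (secondary tosylate) | C[C@@H](OS(=O)(=O)c1ccc(C)cc1)C[C@](O)(C)C[C@H](C)CCC=C(C)C | intermediate (not isolated)
9 | (2S,4S)-2-[(2R)-2,6-dimethylhept-5-en-1-yl]-2,4-dimethyloxetane | C[C@H]1C[C@](C)(C[C@H](C)CCC=C(C)C)O1 | intermediate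
10 | (4R)-5-[(2S,4S)-2,4-dimethyloxetan-2-yl]-4-methylpentanal | C[C@H]1C[C@](C)(C[C@H](C)CCC=O)O1 | intermediate
11 | (2S,4S)-2-[(2R,5E)-6-iodo-2-methylhex-5-en-1-yl]-2,4-dimethyloxetane | C[C@H]1C[C@](C)(C[C@H](C)CC/C=C/I)O1 | intermediate
12 | (E)-1-phenylbuta-1,3-diene | C=C/C=C/c1ccccc1 | starting material
13 | 9-[(3E)-4-phenylbut-3-en-1-yl]-9-borabicyclo[3.3.1]nonane (alkylborane) | C1CC2CCCC(C1)B2CC/C=C/c3ccccc3 | intermediate (not isolated)
14 | (2S,4S)-2,4-dimethyl-2-[(2R,5E,9E)-2-methyl-10-phenyldeca-5,9-dien-1-yl]oxetane | C[C@H]1C[C@](C)(C[C@H](C)CC/C=C/CC/C=C/c2ccccc2)O1 | intermediate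
15 | (2S,4R,6R,9E,13E)-4-hydroperoxy-4,6-dimethyl-14-phenyltetradeca-9,13-dien-2-ol | C[C@H](O)C[C@](C)(OO)C[C@H](C)CC/C=C/CC/C=C/c1ccccc1 | intermediate
16 | (2S,4R,6R,9E,13E)-4,6-dimethyl-14-phenyl-4-[(triethylsilyl)peroxy]tetradeca-9,13-dien-2-ol | C[C@H](O)C[C@](C)(OO[Si](CC)(CC)CC)C[C@H](C)CC/C=C/CC/C=C/c1ccccc1 | intermediate
17 | (4R,6R,9E,13E)-4,6-dimethyl-14-phenyl-4-[(triethylsilyl)peroxy]tetradeca-9,13-dien-2-one | CC(=O)C[C@](C)(OO[Si](CC)(CC)CC)C[C@H](C)CC/C=C/CC/C=C/c1ccccc1 | intermediate
18 | triethyl{[(5R)-3,5-dimethyl-5-[(2R,5E,9E)-2-methyl-10-phenyldeca-5,9-dien-1-yl]-1,2-dioxolan-3-yl]oxy}silane, both C3 epimers (silyloxydioxolane) | C[C@H](CC/C=C/CC/C=C/c1ccccc1)C[C@]1(C)CC(C)(O[Si](CC)(CC)CC)OO1 | intermediate (not isolated)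
19 | (5R)-3,5-dimethyl-5-[(2R,5E,9E)-2-methyl-10-phenyldeca-5,9-dien-1-yl]-1,2-dioxolan-3-ylium trifluoromethanesulfonate (peroxycarbenium triflate) | C[C@H](CC/C=C/CC/C=C/c1ccccc1)C[C@]1(C)CC(C)=[O+]O1.[O-]S(=O)(=O)C(F)(F)F | intermediate (not isolated)
20 | methyl 2-[(3S,5R)-3,5-dimethyl-5-[(2R,5E,9E)-2-methyl-10-phenyldeca-5,9-dien-1-yl]-1,2-dioxolan-3-yl]acetate | C[C@H](CC/C=C/CC/C=C/c1ccccc1)C[C@]1(C)C[C@@](C)(CC(=O)OC)OO1 | intermediate
21 | 2-[(3S,5R)-3,5-dimethyl-5-[(2R,5E,9E)-2-methyl-10-phenyldeca-5,9-dien-1-yl]-1,2-dioxolan-3-yl]acetic acid | C[C@H](CC/C=C/CC/C=C/c1ccccc1)C[C@]1(C)C[C@@](C)(CC(=O)O)OO1 | target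

Total step count: 14. Longest linear sequence: 14 steps (1 → 21).

Steps most likely to fail

Step 13 (proposed method). The silyl transfer and cyclisation may not outpace an intermolecular aldol addition of the ketene acetal to the open-chain ketone, and discrimination between the two faces of the peroxycarbenium ion may be poor. The fallback uses known chemistry and sets out from 17. Acid methanolysis (p-TsOH, MeOH, 0 °C) removes the silyl group, closes the peroxyhemiketal and exchanges it to the isolable (5R)-3-methoxy-3,5-dimethyl-5-[(2R,5E,9E)-2-methyl-10-phenyldeca-5,9-dien-1-yl]-1,2-dioxolane F1. Stoichiometric TiCl4 with the same silyl ketene acetal (CH2Cl2, −78 °C), the established peroxycarbenium substitution of 3-alkoxy-1,2-dioxolanes, then returns to the route at 20.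

Step 10. The activated oxetane may ionise to a free tertiary cation with erosion of configuration, and the acid may promote hydroperoxide addition to, or oligomerisation of, the styrenyl diene. The fallback changes the order of events and sets out from iodoalkene 11, which carries no acid-sensitive alkene. Perhydrolysis of 11 gives (2S,4R,6R,9E)-4-hydroperoxy-10-iodo-4,6-dimethyldec-9-en-2-ol F2. Silylation as in step 11 gives (2S,4R,6R,9E)-10-iodo-4,6-dimethyl-4-[(triethylsilyl)peroxy]dec-9-en-2-ol F3, and Dess–Martin oxidation gives (4R,6R,9E)-10-iodo-4,6-dimethyl-4-[(triethylsilyl)peroxy]dec-9-en-2-one F4. The cyclisation–alkylation of step 13 then gives methyl 2-[(3S,5R)-5-[(2R,5E)-6-iodo-2-methylhex-5-en-1-yl]-3,5-dimethyl-1,2-dioxolan-3-yl]acetate F5. The C11–C15 unit is attached last by B-alkyl Suzuki–Miyaura coupling of F5 with borane 13 under mild conditions (PdCl2(dppf), AsPh3, K3PO4, DMF/H2O, rt), returning to the route at 20.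

Step 6. The tertiary alkoxide may trigger Grob-type fragmentation (to a methyl ketone and propene) or E2 elimination of the secondary sulfonate instead of the 4-exo-tet closure. The fallback sets out from diol 7 and returns at oxetane 9 without generating an alkoxide: cyclodehydration with diethoxytriphenylphosphorane (toluene, 60 °C) activates the secondary hydroxyl as an alkoxyphosphonium ion, which the neutral tertiary hydroxyl displaces with the same inversion. No compound outside the list is made (entry F0).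

Further compounds
F1 | step 13 | (5R)-3-methoxy-3,5-dimethyl-5-[(2R,5E,9E)-2-methyl-10-phenyldeca-5,9-dien-1-yl]-1,2-dioxolane (both C3 epimers) | C[C@H](CC/C=C/CC/C=C/c1ccccc1)C[C@]1(C)CC(C)(OC)OO1
F2 | step 10 | (2S,4R,6R,9E)-4-hydroperoxy-10-iodo-4,6-dimethyldec-9-en-2-ol | C[C@H](O)C[C@](C)(OO)C[C@H](C)CC/C=C/I
F3 | step 10 | (2S,4R,6R,9E)-10-iodo-4,6-dimethyl-4-[(triethylsilyl)peroxy]dec-9-en-2-ol | C[C@H](O)C[C@](C)(OO[Si](CC)(CC)CC)C[C@H](C)CC/C=C/I
F4 | step 10 | (4R,6R,9E)-10-iodo-4,6-dimethyl-4-[(triethylsilyl)peroxy]dec-9-en-2-one | CC(=O)C[C@](C)(OO[Si](CC)(CC)CC)C[C@H](C)CC/C=C/I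
F5 | step 10 | methyl 2-[(3S,5R)-5-[(2R,5E)-6-iodo-2-methylhex-5-en-1-yl]-3,5-dimethyl-1,2-dioxolan-3-yl]acetate | C[C@H](CC/C=C/I)C[C@]1(C)C[C@@](C)(CC(=O)OC)OO1
F0 | step 6 | none | none
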